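The route rests on cutting the C1''–C2'' bond of the lavandulyl chain. C1'' is a benzylic methylene on C8 of ring A, flanked by O1 and the C7 methoxy group, so it can be unmasked as an ortho-quinone methide from 2-(hydroxymethyl)-3-methoxy-5-(methoxymethoxy)phenol, whose only free phenol is the future O1. A chiral enamine of 5-methylhex-4-enal captures it, forming the C1''–C2'' bond, a transient six-membered lactol and the C2'' stereocentre in one operation. The lactol carbon then becomes the isopropenyl carbon; ortho-acetylation, chalcone formation and an enantioselective oxa-Michael closure build ring C and set C2, and one mild acid step frees the three phenols.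

Key step: step 3

Remark: the oxygen para to the hydroxymethyl group (the future 5-OH) is carried as a methoxymethyl ether, not a methyl ether, so that mild acid releases it together with the ring B phenols and no Lewis-acid demethylation is run on the acid-sensitive 1,5-diene; compounds 1, 4 and 17 are taken as purchased.

Step 1
Reactants: 1 2,4-dihydroxy-6-methoxybenzaldehyde
Product: 2 2-hydroxy-6-methoxy-4-(methoxymethoxy)benzaldehyde
Conditions: MOMCl (1.1 equiv), K2CO3, acetone, 0 °C → rt
Reagents that add atoms: chloromethyl methyl ether, COCCl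
Why: Williamson etherification should occur only at the 4-OH, because the 2-OH is held in a hydrogen bond to the aldehyde and is much less nucleophilic.

Step 2
Reactants: 2 2-hydroxy-6-methoxy-4-(methoxymethoxy)benzaldehyde
Product: 3 2-(hydroxymethyl)-3-methoxy-5-(methoxymethoxy)phenol
Conditions: NaBH4, THF/MeOH, 0 °C, 20 min; pH 7 buffer work-up; used at once
Reagents that add atoms: none
Why: Borohydride reduction of a salicylaldehyde is routine, and a cold, short, neutral procedure should prevent premature loss of water from the electron-rich benzyl alcohol.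

Step 3
Reactants: 3 2-(hydroxymethyl)-3-methoxy-5-(methoxymethoxy)phenol; 4 5-methylhex-4-enal
Product: 8 (3R)-5-methoxy-7-(methoxymethoxy)-3-(3-methylbut-2-en-1-yl)chroman-2-ol (anomer mixture), via ortho-quinone methide 5 (not isolated), via catalyst enamine 6 (not isolated), via catalyst-bound aminal 7 (not isolated)
Conditions: (S)-2-[diphenyl(trimethylsilyloxy)methyl]pyrrolidine (20 mol%), PhCO2H (20 mol%), 4 (3 equiv), CHCl3, rt → 40 °C, 3 added slowly by syringe pump
Reagents that add atoms: water, O (formed in the flask)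
Why: Benzoic acid-assisted loss of water from 3 gives ortho-quinone methide 5, stabilised by the ortho methoxy and para methoxymethoxy groups, while the catalyst condenses with 4 to the E-enamine 6; the enamine β-carbon adds to the exocyclic methylene (C1''–C2'' bond), the phenoxide oxygen closes onto the iminium carbon to give aminal 7, and hydrolysis releases lactol 8 and the catalyst. The closest known reaction type is the aminocatalytic enantioselective formal [4+2] cycloaddition of in situ ortho-quinone methides with enolisable aldehydes, which gives 3-substituted chroman-2-ols. The one new ring, the six-membered O1–C2–C3–C4–C4a–C8a dihydropyran, is closed through its C–O bond by 6-exo-trig attack of the phenoxide on the iminium carbon (or, if concerted, as the second bond of an inverse-demand oxa-[4+2]). The C3 stereocentre (the future C2'') is set under catalyst control: the diphenyl(silyloxy)methyl group shields one face of the anti E-enamine, so the methylene carbon should add to the open Si face and C3 should emerge R, whereas the anomeric C2 is uncontrolled and is erased later. The step needs capture of 5 by the enamine and a configurationally stable product: the single free phenol and the capped para oxygen allow only one quinone methide, slow addition of 3 into excess 4 keeps 5 from alkylating a second molecule of 3, and closure to the lactol masks the α-branched aldehyde against amine-mediated epimerisation.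

Step 4
Reactants: 8 (3R)-5-methoxy-7-(methoxymethoxy)-3-(3-methylbut-2-en-1-yl)chroman-2-ol
Product: 10 2-[(2R)-3-hydroxy-2-(3-methylbut-2-en-1-yl)butyl]-3-methoxy-5-(methoxymethoxy)phenol (carbinol epimers), via open-chain aldehyde 9 (not isolated)
Conditions: MeMgBr (4 equiv), THF, 0 °C → rt; aq NH4Cl
Reagents that add atoms: methylmagnesium bromide, C[Mg]Br
Why: In this Grignard addition to a lactol, deprotonation opens the hemiacetal to the aldehyde phenoxide, which a second equivalent should trap faster than it enolises, so the adjacent stereocentre is kept and the new carbinol centre is of no consequence.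

Step 5
Reactants: 10 2-[(2R)-3-hydroxy-2-(3-methylbut-2-en-1-yl)butyl]-3-methoxy-5-(methoxymethoxy)phenol
Product: 11 (3R)-4-[2-methoxy-4-(methoxymethoxy)-6-{[2-(trimethylsilyl)ethoxy]methoxy}phenyl]-3-(3-methylbut-2-en-1-yl)butan-2-ol (carbinol epimers)
Conditions: SEMCl (1.1 equiv), K2CO3, DMF, 0 °C → rt
Reagents that add atoms: 2-(trimethylsilyl)ethoxymethyl chloride, C[Si](C)(C)CCOCCl
Why: Williamson etherification under carbonate conditions should alkylate the phenoxide and not the neutral secondary alcohol, installing a fluoride-labile acetal that protects the phenol and later directs lithiation.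

Step 6
Reactants: 11 (3R)-4-[2-methoxy-4-(methoxymethoxy)-6-{[2-(trimethylsilyl)ethoxy]methoxy}phenyl]-3-(3-methylbut-2-en-1-yl)butan-2-ol
Product: 12 (3R)-4-[2-methoxy-4-(methoxymethoxy)-6-{[2-(trimethylsilyl)ethoxy]methoxy}phenyl]-3-(3-methylbut-2-en-1-yl)butan-2-one
Conditions: DMP (1,1,1-triacetoxy-1,2-benziodoxol-3(1H)-one), NaHCO3, CH2Cl2, 0 °C → rt
Reagents that add atoms: none
Why: Buffered periodinane oxidation of a secondary alcohol should give the methyl ketone under near-neutral conditions that neither enolise the adjacent tertiary stereocentre nor touch the alkene or the acetal ethers.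

Step 7
Reactants: 12 (3R)-4-[2-methoxy-4-(methoxymethoxy)-6-{[2-(trimethylsilyl)ethoxy]methoxy}phenyl]-3-(3-methylbut-2-en-1-yl)butan-2-one
Product: 13 trimethyl{2-[(3-methoxy-5-(methoxymethoxy)-2-[(2R)-5-methyl-2-(prop-1-en-2-yl)hex-4-en-1-yl]phenoxy)methoxy]ethyl}silane
Conditions: Ph3PCH3Br, KOtBu, THF, 0 °C → rt (ylide preformed, ketone added at 0 °C)
Reagents that add atoms: methyltriphenylphosphonium bromide, C[P+](c1ccccc1)(c1ccccc1)c1ccccc1.[Br-]
Why: Wittig methylenation of a methyl ketone is fast at 0 °C and the ylide is too weak a base to deprotonate the hindered tertiary α-carbon at a competitive rate, so the C2'' configuration should pass into the allylic position, where it is no longer labile.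

Step 8
Reactants: 13 trimethyl{2-[(3-methoxy-5-(methoxymethoxy)-2-[(2R)-5-methyl-2-(prop-1-en-2-yl)hex-4-en-1-yl]phenoxy)methoxy]ethyl}silane
Product: 15 1-[4-methoxy-6-(methoxymethoxy)-3-[(2R)-5-methyl-2-(prop-1-en-2-yl)hex-4-en-1-yl]-2-{[2-(trimethylsilyl)ethoxy]methoxy}phenyl]ethan-1-one, via aryllithium 14 (not isolated)
Conditions: n-BuLi (1.3 equiv), THF, 0 °C, 1 h; then MeC(O)N(OMe)Me, −78 → 0 °C; aq NH4Cl
Reagents that add atoms: N-methoxy-N-methylacetamide, CC(=O)N(C)OC
Why: In this directed ortho-metalation and acylation, the ring hydrogen flanked by the two acetal ethers should be lithiated in preference to the one between the methoxy and methoxymethoxy groups, and the N-methoxy-N-methylamide acylates the aryllithium once only.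

Step 9
Reactants: 15 1-[4-methoxy-6-(methoxymethoxy)-3-[(2R)-5-methyl-2-(prop-1-en-2-yl)hex-4-en-1-yl]-2-{[2-(trimethylsilyl)ethoxy]methoxy}phenyl]ethan-1-one
Product: 16 1-[2-hydroxy-4-methoxy-6-(methoxymethoxy)-3-[(2R)-5-methyl-2-(prop-1-en-2-yl)hex-4-en-1-yl]phenyl]ethan-1-one
Conditions: TBAF, THF, 50 °C; aq NH4Cl
Reagents that add atoms: none
Why: Fluoride-induced fragmentation of the silylethoxymethyl acetal (attack at silicon, loss of ethene and formaldehyde) should release the phenol ortho to the acetyl group, while the methoxymethyl ether has no silicon trigger and stays.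

Step 10
Reactants: 17 2,6-dihydroxybenzaldehyde
Product: 18 2,6-bis(methoxymethoxy)benzaldehyde
Conditions: NaH (2.5 equiv), MOMCl (2.5 equiv), DMF, 0 °C → rt
Reagents that add atoms: chloromethyl methyl ether, COCCl
Why: Williamson etherification of the preformed bis-phenoxide overcomes the hydrogen bonding of both hydroxyls to the aldehyde and gives a base-stable, acid-labile protected aldehyde.

Step 11
Reactants: 16 1-[2-hydroxy-4-methoxy-6-(methoxymethoxy)-3-[(2R)-5-methyl-2-(prop-1-en-2-yl)hex-4-en-1-yl]phenyl]ethan-1-one; 18 2,6-bis(methoxymethoxy)benzaldehyde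
Product: 20 (2E)-3-[2,6-bis(methoxymethoxy)phenyl]-1-[2-hydroxy-4-methoxy-6-(methoxymethoxy)-3-[(2R)-5-methyl-2-(prop-1-en-2-yl)hex-4-en-1-yl]phenyl]prop-2-en-1-one, via aldol adduct 19 (not isolated)
Conditions: KOH (50% aq), EtOH, rt, 24–48 h; then cold dilute HCl to pH 5
Reagents that add atoms: none
Why: Claisen–Schmidt condensation of a 2'-hydroxyacetophenone with a non-enolisable aldehyde should give the E-chalcone by aldol addition and E1cB dehydration, the methoxymethyl ethers and the non-acidic allylic stereocentre being stable to hydroxide.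

Step 12
Reactants: 20 (2E)-3-[2,6-bis(methoxymethoxy)phenyl]-1-[2-hydroxy-4-methoxy-6-(methoxymethoxy)-3-[(2R)-5-methyl-2-(prop-1-en-2-yl)hex-4-en-1-yl]phenyl]prop-2-en-1-one
Product: 21 (2S)-2-[2,6-bis(methoxymethoxy)phenyl]-7-methoxy-5-(methoxymethoxy)-8-[(2R)-5-methyl-2-(prop-1-en-2-yl)hex-4-en-1-yl]-2,3-dihydro-4H-chromen-4-one
Conditions: N-[3,5-bis(trifluoromethyl)phenyl]-N'-(9-deoxy-epi-quinidin-9-yl)thiourea (20 mol%), toluene, rt → 40 °C
Reagents that add atoms: none
Why: In this enantioselective intramolecular oxa-Michael addition (6-endo-trig), the quinuclidine activates the only free phenol and the thiourea binds the enone carbonyl, so the phenoxide should add to one face of the β-carbon and set C2 as S under catalyst control; the quinidine series is chosen by analogy with its sense in enone conjugate additions, the quinine-derived pseudoenantiomer giving the mirror sense.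

Step 13
Reactants: 21 (2S)-2-[2,6-bis(methoxymethoxy)phenyl]-7-methoxy-5-(methoxymethoxy)-8-[(2R)-5-methyl-2-(prop-1-en-2-yl)hex-4-en-1-yl]-2,3-dihydro-4H-chromen-4-one
Product: 22 Exiguaflavanone B, (2S)-2-(2,6-dihydroxyphenyl)-5-hydroxy-7-methoxy-8-[(2R)-5-methyl-2-(prop-1-en-2-yl)hex-4-en-1-yl]-2,3-dihydro-4H-chromen-4-one
Conditions: HCl (3 M aq), MeOH, rt → 40 °C
Reagents that add atoms: none
Why: Acid-catalysed acetal cleavage should remove the three methoxymethyl groups under conditions mild enough to leave the 7-methyl ether, both alkenes and the C2 centre untouched.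

Compound list
1 | 2,4-dihydroxy-6-methoxybenzaldehyde | O=Cc1c(O)cc(O)cc1OC | starting material
2 | 2-hydroxy-6-methoxy-4-(methoxymethoxy)benzaldehyde | O=Cc1c(O)cc(OCOC)cc1OC | intermediate
3 | 2-(hydroxymethyl)-3-methoxy-5-(methoxymethoxy)phenol | OCc1c(O)cc(OCOC)cc1OC | intermediate
4 | 5-methylhex-4-enal | CC(C)=CCCC=O | starting material
5 | 5-methoxy-3-(methoxymethoxy)-6-methylidenecyclohexa-2,4-dien-1-one (ortho-quinone methide) | C=C1C(=O)C=C(OCOC)C=C1OC | intermediate
6 | (2S)-2-[diphenyl(trimethylsilyloxy)methyl]-1-[(1E)-5-methylhexa-1,4-dien-1-yl]pyrrolidine (catalyst enamine) | CC(C)=CC/C=C/N1CCC[C@H]1C(c1ccccc1)(c1ccccc1)O[Si](C)(C)C | intermediate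
7 | (3R)-2-{(2S)-2-[diphenyl(trimethylsilyloxy)methyl]pyrrolidin-1-yl}-5-methoxy-7-(methoxymethoxy)-3-(3-methylbut-2-en-1-yl)chromane (aminal, C2 unassigned) | C1(N2CCC[C@H]2C(c2ccccc2)(c2ccccc2)O[Si](C)(C)C)[C@H](CC=C(C)C)Cc2c(OC)cc(OCOC)cc2O1 | intermediate
8 | (3R)-5-methoxy-7-(methoxymethoxy)-3-(3-methylbut-2-en-1-yl)chroman-2-ol (anomer mixture) | OC1[C@H](CC=C(C)C)Cc2c(OC)cc(OCOC)cc2O1 | intermediate
9 | (2R)-2-{[2-hydroxy-6-methoxy-4-(methoxymethoxy)phenyl]methyl}-5-methylhex-4-enal | O=C[C@H](CC=C(C)C)Cc1c(O)cc(OCOC)cc1OC | intermediate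
10 | 2-[(2R)-3-hydroxy-2-(3-methylbut-2-en-1-yl)butyl]-3-methoxy-5-(methoxymethoxy)phenol (carbinol epimers) | CC(O)[C@H](CC=C(C)C)Cc1c(O)cc(OCOC)cc1OC | intermediate
11 | (3R)-4-[2-methoxy-4-(methoxymethoxy)-6-{[2-(trimethylsilyl)ethoxy]methoxy}phenyl]-3-(3-methylbut-2-en-1-yl)butan-2-ol (carbinol epimers) | CC(O)[C@H](CC=C(C)C)Cc1c(OCOCC[Si](C)(C)C)cc(OCOC)cc1OC | intermediate
12 | (3R)-4-[2-methoxy-4-(methoxymethoxy)-6-{[2-(trimethylsilyl)ethoxy]methoxy}phenyl]-3-(3-methylbut-2-en-1-yl)butan-2-one | CC(=O)[C@H](CC=C(C)C)Cc1c(OCOCC[Si](C)(C)C)cc(OCOC)cc1OC | intermediate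
13 | trimethyl{2-[(3-methoxy-5-(methoxymethoxy)-2-[(2R)-5-methyl-2-(prop-1-en-2-yl)hex-4-en-1-yl]phenoxy)methoxy]ethyl}silane | C=C(C)[C@H](CC=C(C)C)Cc1c(OCOCC[Si](C)(C)C)cc(OCOC)cc1OC | intermediate
14 | [4-methoxy-6-(methoxymethoxy)-3-[(2R)-5-methyl-2-(prop-1-en-2-yl)hex-4-en-1-yl]-2-{[2-(trimethylsilyl)ethoxy]methoxy}phenyl]lithium | C=C(C)[C@H](CC=C(C)C)Cc1c(OCOCC[Si](C)(C)C)c([Li])c(OCOC)cc1OC | intermediate
15 | 1-[4-methoxy-6-(methoxymethoxy)-3-[(2R)-5-methyl-2-(prop-1-en-2-yl)hex-4-en-1-yl]-2-{[2-(trimethylsilyl)ethoxy]methoxy}phenyl]ethan-1-one | C=C(C)[C@H](CC=C(C)C)Cc1c(OCOCC[Si](C)(C)C)c(C(C)=O)c(OCOC)cc1OC | intermediate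
16 | 1-[2-hydroxy-4-methoxy-6-(methoxymethoxy)-3-[(2R)-5-methyl-2-(prop-1-en-2-yl)hex-4-en-1-yl]phenyl]ethan-1-one | C=C(C)[C@H](CC=C(C)C)Cc1c(O)c(C(C)=O)c(OCOC)cc1OC | intermediate
17 | 2,6-dihydroxybenzaldehyde | O=Cc1c(O)cccc1O | starting material
18 | 2,6-bis(methoxymethoxy)benzaldehyde | O=Cc1c(OCOC)cccc1OCOC | intermediate
19 | 3-[2,6-bis(methoxymethoxy)phenyl]-3-hydroxy-1-[2-hydroxy-4-methoxy-6-(methoxymethoxy)-3-[(2R)-5-methyl-2-(prop-1-en-2-yl)hex-4-en-1-yl]phenyl]propan-1-one (carbinol epimers) | C=C(C)[C@H](CC=C(C)C)Cc1c(O)c(C(=O)CC(O)c2c(OCOC)cccc2OCOC)c(OCOC)cc1OC | intermediate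
20 | (2E)-3-[2,6-bis(methoxymethoxy)phenyl]-1-[2-hydroxy-4-methoxy-6-(methoxymethoxy)-3-[(2R)-5-methyl-2-(prop-1-en-2-yl)hex-4-en-1-yl]phenyl]prop-2-en-1-one | C=C(C)[C@H](CC=C(C)C)Cc1c(O)c(C(=O)/C=C/c2c(OCOC)cccc2OCOC)c(OCOC)cc1OC | intermediate
21 | (2S)-2-[2,6-bis(methoxymethoxy)phenyl]-7-methoxy-5-(methoxymethoxy)-8-[(2R)-5-methyl-2-(prop-1-en-2-yl)hex-4-en-1-yl]-2,3-dihydro-4H-chromen-4-one | C=C(C)[C@H](CC=C(C)C)Cc1c(OC)cc(OCOC)c2c1O[C@H](c1c(OCOC)cccc1OCOC)CC2=O | intermediate
22 | Exiguaflavanone B, (2S)-2-(2,6-dihydroxyphenyl)-5-hydroxy-7-methoxy-8-[(2R)-5-methyl-2-(prop-1-en-2-yl)hex-4-en-1-yl]-2,3-dihydro-4H-chromen-4-one | C=C(C)[C@H](CC=C(C)C)Cc1c(OC)cc(O)c2c1O[C@H](c1c(O)cccc1O)CC2=O | target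

Total step count: 13. Longest linear sequence: 12 steps (steps 1–9 and 11–13); step 10 is a one-step side branch.

Steps most likely to fail

1. Step 3 (key step). The quinone methide may be consumed by a second molecule of the electron-rich phenol (oligomeric diarylmethanes), or be parked on the secondary amine as a Mannich base, faster than the enamine captures it. Face selectivity may also erode if the lactol reopens and re-enters the enamine cycle. The fallback forms the stereocentre by auxiliary-controlled enolate alkylation and uses no quinone methide. It sets out from 2. NaH and SEMCl in DMF give the fully protected aldehyde F1. Horner–Wadsworth–Emmons olefination with triethyl phosphonoacetate (NaH, THF) gives the ethyl E-cinnamate F2. Hydrogenation (H2, Pd/C, EtOAc) gives the saturated ester F3, and LiOH (THF/H2O) gives the arylpropanoic acid F4. Its mixed pivalic anhydride acylates lithiated (4R)-4-benzyl-1,3-oxazolidin-2-one to the N-acyl oxazolidinone F5. NaN(SiMe3)2 then prenyl bromide (THF, −78 °C) should alkylate the chelated Z-enolate on the face away from the benzyl group to give the 2R alkylated imide F6. LiOH/H2O2 removes the auxiliary to give the carboxylic acid F7, and MeLi (2.2 equiv, Et2O, 0 °C) converts the acid into methyl ketone 12, where the route is rejoined.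

2. Step 12. Face discrimination may be poor at a β-carbon that carries a 2,6-disubstituted aryl group, and slow turnover would let uncatalysed closure feed in the C2 epimer, which differs from 21 only at a remote centre and would be hard to remove. The fallback replaces asymmetric induction by a resolution. It sets out from 20. NaOAc in EtOH at reflux closes the ring without control to give the flavanone as a mixture of C2 epimers F8. Asymmetric transfer hydrogenation with RuCl(p-cymene)[(R,R)-TsDPEN] in HCO2H/Et3N then serves as a kinetic resolution. The catalyst should deliver hydride to give a 4R carbinol, which only the 2R epimer can accept on the face away from its C2 aryl group; that epimer should therefore be reduced to the cis-(2R,4R)-flavan-4-ol F9 while the 2S ketone is left. Chromatography separates ketone from alcohol and returns the route at 21.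

3. Step 8. Lithiation may go to the ring hydrogen between the methoxy and methoxymethoxy groups or to a benzylic or allylic position, and the hindered aryllithium may deprotonate the acetamide and not add to it. The fallback replaces directed lithiation by an ortho-formylation of the free phenol. It sets out from 13. TBAF (THF, 50 °C) gives the lavandulyl phenol F10. MgCl2, Et3N and paraformaldehyde (MeCN, reflux) should formylate its only free ortho position to give the salicylaldehyde F11. MeMgBr (THF, 0 °C) gives the benzylic carbinol F12, which is oxidised without purification with MnO2 (CH2Cl2, rt) to 16, where the route is rejoined.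

Further compounds
F1 | step 3 | 2-methoxy-4-(methoxymethoxy)-6-{[2-(trimethylsilyl)ethoxy]methoxy}benzaldehyde | O=Cc1c(OCOCC[Si](C)(C)C)cc(OCOC)cc1OC
F2 | step 3 | ethyl (2E)-3-[2-methoxy-4-(methoxymethoxy)-6-{[2-(trimethylsilyl)ethoxy]methoxy}phenyl]prop-2-enoate | CCOC(=O)/C=C/c1c(OCOCC[Si](C)(C)C)cc(OCOC)cc1OC
F3 | step 3 | ethyl 3-[2-methoxy-4-(methoxymethoxy)-6-{[2-(trimethylsilyl)ethoxy]methoxy}phenyl]propanoate | CCOC(=O)CCc1c(OCOCC[Si](C)(C)C)cc(OCOC)cc1OC
F4 | step 3 | 3-[2-methoxy-4-(methoxymethoxy)-6-{[2-(trimethylsilyl)ethoxy]methoxy}phenyl]propanoic acid | OC(=O)CCc1c(OCOCC[Si](C)(C)C)cc(OCOC)cc1OC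
F5 | step 3 | (4R)-4-benzyl-3-{3-[2-methoxy-4-(methoxymethoxy)-6-{[2-(trimethylsilyl)ethoxy]methoxy}phenyl]propanoyl}-1,3-oxazolidin-2-one | O=C(CCc1c(OCOCC[Si](C)(C)C)cc(OCOC)cc1OC)N1[C@H](Cc2ccccc2)COC1=O
F6 | step 3 | (4R)-4-benzyl-3-[(2R)-2-{[2-methoxy-4-(methoxymethoxy)-6-{[2-(trimethylsilyl)ethoxy]methoxy}phenyl]methyl}-5-methylhex-4-enoyl]-1,3-oxazolidin-2-one | O=C([C@H](CC=C(C)C)Cc1c(OCOCC[Si](C)(C)C)cc(OCOC)cc1OC)N1[C@H](Cc2ccccc2)COC1=O
F7 | step 3 | (2R)-2-{[2-methoxy-4-(methoxymethoxy)-6-{[2-(trimethylsilyl)ethoxy]methoxy}phenyl]methyl}-5-methylhex-4-enoic acid | OC(=O)[C@H](CC=C(C)C)Cc1c(OCOCC[Si](C)(C)C)cc(OCOC)cc1OC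
F8 | step 12 | (2RS)-2-[2,6-bis(methoxymethoxy)phenyl]-7-methoxy-5-(methoxymethoxy)-8-[(2R)-5-methyl-2-(prop-1-en-2-yl)hex-4-en-1-yl]-2,3-dihydro-4H-chromen-4-one (C2 epimer mixture) | C=C(C)[C@H](CC=C(C)C)Cc1c(OC)cc(OCOC)c2c1OC(c1c(OCOC)cccc1OCOC)CC2=O
F9 | step 12 | (2R,4R)-2-[2,6-bis(methoxymethoxy)phenyl]-7-methoxy-5-(methoxymethoxy)-8-[(2R)-5-methyl-2-(prop-1-en-2-yl)hex-4-en-1-yl]-3,4-dihydro-2H-chromen-4-ol | C=C(C)[C@H](CC=C(C)C)Cc1c(OC)cc(OCOC)c2c1O[C@@H](c1c(OCOC)cccc1OCOC)C[C@H]2O
F10 | step 8 | 3-methoxy-5-(methoxymethoxy)-2-[(2R)-5-methyl-2-(prop-1-en-2-yl)hex-4-en-1-yl]phenol | C=C(C)[C@H](CC=C(C)C)Cc1c(O)cc(OCOC)cc1OC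
F11 | step 8 | 2-hydroxy-4-methoxy-6-(methoxymethoxy)-3-[(2R)-5-methyl-2-(prop-1-en-2-yl)hex-4-en-1-yl]benzaldehyde | C=C(C)[C@H](CC=C(C)C)Cc1c(O)c(C=O)c(OCOC)cc1OC
F12 | step 8 | 1-[2-hydroxy-4-methoxy-6-(methoxymethoxy)-3-[(2R)-5-methyl-2-(prop-1-en-2-yl)hex-4-en-1-yl]phenyl]ethan-1-ol (carbinol epimers) | C=C(C)[C@H](CC=C(C)C)Cc1c(O)c(C(C)O)c(OCOC)cc1OC
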